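Amounts first: each reading of the teal run gives substrate and target as fractions of the substrate charged, and the two do not add up to the whole, so part of the charge stands in an unseen form.

| setting | teal | flask |
|---|---|---|
| substrate | 0.60 M | 0.30 M |
| partner | 0.45 M | 0.450 M |
| remark | run made earlier |  |
| time |  | 5.0 min |

- teal (time / s: target / %, substrate / %): 10.0: 5.1, 72.1; 15.0: 10.1, 66.7; 25.0: 17.7, 60.0; 30.0: 22.3, 57.2

(each reading ± 0.5 percentage points)

- when, up to 5.0 min, the flask holds most target
- the amount of target, in percent of the substrate charged, at that time
- earliest time at which at least nineteen twentieths of that best amount are there, in min
- latest time at which they still are, in min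

What do you work with? The fraction left, meaning what is not yet target: 77.7 % of the charge in the teal run at 30.0 s.

Why that? Substrate over the fraction left reads 0.736 there, and that ratio can be followed from reading to reading. I call this the free share, the part of the not-yet-target still standing as substrate, a pre-equilibrium ratio.

Is it steady? In the teal run, 15.0 s gives 0.742 and 25.0 s gives 0.729, steady within the scatter of 0.5 percentage points. The reading at 10.0 s is higher, at 0.760. This looks like a fast lag with a short time constant, its transient over by the later readings of the teal run.

But the flask holds half the substrate of the teal run, so why carry the share over? As an assumption: if the exchange is one to one, both directions scale with the amount, and the ratio does not depend on the charge. The teal run, with its one charge, does not test this.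

What do you commit to? Not a time, since the share has no clock in it. I commit to a pairing: in the flask, substrate equals the free share times the fraction left.

The forecast puts the best at 96 % at 5 min, open at 3.7 min and shut at 5 min, reasoning that “Thirty seconds of data show no target loss”. By my own pairing, that target would stand beside 2.94 % substrate.

The flask's best is 46.0 % at 2.05 min, with open at 1.32 min and shut at 3.43 min.

    2 second intermediate → homo product (k = 0.00726 M⁻¹ s⁻¹)
    open intermediate + second intermediate ⇌ target (K = 14.7 M⁻¹, k = 0.175 M⁻¹ s⁻¹)
    partner → second intermediate (k = 0.0880 s⁻¹)
    substrate ⇌ open intermediate (K = 0.411, k = 0.0753 s⁻¹)

The flask peaks inside the window, and its target reads 40.1 % at 5.00 min, with partner at 0 % by 2.05 min. The free share is substrate over substrate plus open intermediate. At 2.05 min the flask's target of 46.0 % pairs with a reckoned 39.7 % substrate, and the flask holds 38.3 %. A neighbour flask, the same but charged with 1.1 M of partner, ends at 5.00 min with 50.6 % target. The pairing reckons 36.4 % substrate for it, and that neighbour flask holds 34.8 %.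

The runs were computed for an exercise, and the scatter is random.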